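**Retrosynthetic overview**
1. Aryl–CH2 bond: 2,4-dihydroxyacetophenone 1 + prenol 2 give prenyl ketone 3 by a new boron-chelate-templated C3-prenylation; pivaloyl chloride 4 then masks both phenols (5).
2. Diol C–O bonds: Shi chiral-ketone epoxidation of 5 (metal-free, sets the only stereocenter) gives (R)-epoxide 6, which water opens at the tertiary carbon in the same flask to (R)-diol 7.
3. Enone C=C: 7 + 4-hydroxybenzaldehyde 8; KOH cleaves the esters (9) and drives the Claisen–Schmidt condensation to target 10.
4. Rings: neither benzene ring is built; the only ring formed is the oxirane of 6, made and opened in step 3.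

Assumption: the stereocenter of the target is (R), as read from the SMILES; the D-fructose-derived Shi ketone serves only as catalyst, and 1, 2, 4 and 8 are achiral commercial materials.

**Step 1**
Reactants: 1 2,4-dihydroxyacetophenone; 2 3-methylbut-2-en-1-ol (prenol)
Product: 3 1-[2,4-dihydroxy-3-(3-methylbut-2-en-1-yl)phenyl]ethan-1-one
Conditions: C6F5B(OH)2 (20 mol %), 2 (1.2 equiv), 1,2-dichloroethane, 45 °C, 16 h
Reagents that add atoms: 3-methylbut-2-en-1-ol (2), CC(C)=CCO
Why: Proposed new method: a chelate-templated dehydrative C3-prenylation in which the electron-poor boronic acid binds the 2-OH/C=O pair of 1 as a six-membered boron chelate, exchanges its remaining B–OH for prenol and ionises the B–O–allyl bond, so that the dimethylallyl cation is released as a contact ion pair beside C3 (doubly activated and the only free position ortho to the boron-bound oxygen) and is captured there at its primary terminus through a six-membered cyclic transition state, the arenium proton returning to the borate oxygen to regenerate the catalyst; the closest known reaction types are boronic-acid-catalysed Friedel–Crafts allylation of arenes with allylic alcohols and the phenylboronic-acid-templated ortho-hydroxyalkylation of phenols with aldehydes.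

**Step 2**
Reactants: 3 1-[2,4-dihydroxy-3-(3-methylbut-2-en-1-yl)phenyl]ethan-1-one; 4 pivaloyl chloride
Product: 5 4-acetyl-2-(3-methylbut-2-en-1-yl)-1,3-phenylene bis(2,2-dimethylpropanoate)
Conditions: 4 (3 equiv), Et3N (4 equiv), DMAP (20 mol %), CH2Cl2, 0 °C → 40 °C
Reagents that add atoms: pivaloyl chloride (4), CC(C)(C)C(=O)Cl
Why: DMAP-catalysed O-acylation (nucleophilic catalysis through the N-acylpyridinium ion) esterifies both phenols, including the hindered chelated 2-OH, and the resulting hindered, electron-poor ester oxygens cannot attack the epoxide made in step 3.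

**Step 3**
Reactants: 5 4-acetyl-2-(3-methylbut-2-en-1-yl)-1,3-phenylene bis(2,2-dimethylpropanoate)
Product: 7 4-acetyl-2-[(2R)-2,3-dihydroxy-3-methylbutyl]-1,3-phenylene bis(2,2-dimethylpropanoate), via (R)-epoxide 6 (not isolated)
Conditions: Shi ketone (1,2:4,5-di-O-isopropylidene-β-D-erythro-2,3-hexodiulo-2,6-pyranose, 30 mol %), Oxone (2KHSO5·KHSO4·K2SO4, 1.4 equiv), K2CO3 (5.8 equiv), Bu4NHSO4 (4 mol %), MeCN/aq. Na2B4O7–Na2EDTA buffer, 0 °C, 2 h; then 1 M H2SO4 to pH 2, 0 °C → rt, 1 h
Reagents that add atoms: potassium peroxymonosulfate (active part of Oxone), [K+].[O-]S(=O)(=O)OO; water, O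
Why: Shi asymmetric epoxidation followed by acid-catalysed epoxide hydrolysis: the dioxirane formed catalytically from the D-fructose-derived ketone transfers oxygen to the electron-rich trisubstituted olefin through the spiro transition state on the face that gives the (R)-epoxide (the sense observed for R–CH2–CH=CMe2 olefins), and on acidification water opens the protonated oxirane at the tertiary carbon, so the C–O bond at the stereocenter is untouched and (R) is retained in the diol.

**Step 4**
Reactants: 7 4-acetyl-2-[(2R)-2,3-dihydroxy-3-methylbutyl]-1,3-phenylene bis(2,2-dimethylpropanoate); 8 4-hydroxybenzaldehyde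
Product: 10 (2E)-1-{3-[(2R)-2,3-dihydroxy-3-methylbutyl]-2,4-dihydroxyphenyl}-3-(4-hydroxyphenyl)prop-2-en-1-one, via free dihydroxy ketone 9 (not isolated)
Conditions: KOH (50% aq., 20 equiv), 8 (2 equiv), EtOH, argon, rt → 45 °C, 36 h; then 1 M HCl to pH 4, 0 °C
Reagents that add atoms: 4-hydroxybenzaldehyde (8), O=Cc1ccc(O)cc1
Why: Aqueous hydroxide first saponifies both aryl pivalates (faster in water than Baker–Venkataraman acyl transfer) and the liberated methyl ketone then undergoes Claisen–Schmidt condensation (aldol addition, E1cB dehydration) to the thermodynamic E-enone, while the diol has no leaving group so the stereocenter is untouched and cold mild acidification avoids flavanone closure.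

**Compound list**
1 | 2,4-dihydroxyacetophenone | CC(=O)c1ccc(O)cc1O | starting material
2 | 3-methylbut-2-en-1-ol (prenol) | CC(C)=CCO | starting material
3 | 1-[2,4-dihydroxy-3-(3-methylbut-2-en-1-yl)phenyl]ethan-1-one | CC(=O)c1ccc(O)c(CC=C(C)C)c1O | intermediate
4 | pivaloyl chloride | CC(C)(C)C(=O)Cl | starting material
5 | 4-acetyl-2-(3-methylbut-2-en-1-yl)-1,3-phenylene bis(2,2-dimethylpropanoate) | CC(=O)c1ccc(OC(=O)C(C)(C)C)c(CC=C(C)C)c1OC(=O)C(C)(C)C | intermediate
6 | 4-acetyl-2-{[(2R)-3,3-dimethyloxiran-2-yl]methyl}-1,3-phenylene bis(2,2-dimethylpropanoate) | CC1(C)O[C@@H]1Cc1c(OC(=O)C(C)(C)C)ccc(C(C)=O)c1OC(=O)C(C)(C)C | intermediate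
7 | 4-acetyl-2-[(2R)-2,3-dihydroxy-3-methylbutyl]-1,3-phenylene bis(2,2-dimethylpropanoate) | CC(C)(O)[C@H](O)Cc1c(OC(=O)C(C)(C)C)ccc(C(C)=O)c1OC(=O)C(C)(C)C | intermediate
8 | 4-hydroxybenzaldehyde | O=Cc1ccc(O)cc1 | starting material
9 | 1-{3-[(2R)-2,3-dihydroxy-3-methylbutyl]-2,4-dihydroxyphenyl}ethan-1-one | CC(C)(O)[C@H](O)Cc1c(O)ccc(C(C)=O)c1O | intermediate
10 | (2E)-1-{3-[(2R)-2,3-dihydroxy-3-methylbutyl]-2,4-dihydroxyphenyl}-3-(4-hydroxyphenyl)prop-2-en-1-one | CC(C)(O)[C@H](O)Cc1c(O)ccc(C(=O)/C=C/c2ccc(O)cc2)c1O | target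

**Step count and risks**
Total steps: 4. Longest linear sequence: 4 steps (1 → 3 → 5 → 7 → 10).

Steps most likely to fail:

- **Step 1 (proposed new prenylation).** The chelate may deactivate the ring too much, or the cation may escape the template and give C5-prenyl, O-prenyl or chroman products. The fallback uses known chemistry, sets out from 1 and comes back at 3. Ketone 1 is alkylated at its non-chelated 4-OH with 3-chloro-3-methylbut-1-yne (K2CO3, KI, acetone, reflux) to 1-[2-hydroxy-4-(2-methylbut-3-yn-2-yloxy)phenyl]ethan-1-one F1. The alkyne is semi-hydrogenated (H2, Pd/CaCO3 poisoned with Pb(OAc)2, quinoline, EtOAc, rt) to 1-[2-hydroxy-4-(2-methylbut-3-en-2-yloxy)phenyl]ethan-1-one F2. Heating (N,N-diethylaniline, 130 °C) then effects the aromatic Claisen rearrangement, which is directed to C3 by the bond fixation of the chelated ring and delivers the allyl unit with transposition as the prenyl group of 3.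

- **Step 3 (Shi epoxidation and hydrolysis).** The aryl pivalates, above all the one next to the acetyl group, may be partly cleaved in the pH 10.5 buffer; a freed phenoxide would close onto the epoxide to a dihydrobenzofuran. The fallback sets out from 3 and comes back at 9, replacing the esters by base-stable acetals and separating the stages. Ketone 3 is treated with NaH and chloromethyl methyl ether (DMF, 0 °C → rt) to give 1-[2,4-bis(methoxymethoxy)-3-(3-methylbut-2-en-1-yl)phenyl]ethan-1-one F3. The same Shi epoxidation (MeCN/dimethoxymethane, epoxide isolated) gives 1-[3-{[(2R)-3,3-dimethyloxiran-2-yl]methyl}-2,4-bis(methoxymethoxy)phenyl]ethan-1-one F4. Dilute HClO4 in THF/H2O at 0 °C opens it to 1-{3-[(2R)-2,3-dihydroxy-3-methylbutyl]-2,4-bis(methoxymethoxy)phenyl}ethan-1-one F5. HCl in MeOH at rt removes both acetals and gives 9, isolated this time, which is condensed with 8 under the conditions of step 4.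

- **Step 4 (ester cleavage and unprotected Claisen–Schmidt).** The phenoxide-bearing ketone and the 4-oxidobenzaldehyde are both sluggish, so conversion may stall; expect a modest yield. The fallback sets out from 7 and comes back at 10. Diol 7 is condensed under the same KOH/EtOH conditions with the non-ionisable and far more electrophilic 4-(methoxymethoxy)benzaldehyde (COCOc1ccc(C=O)cc1) to give (2E)-1-{3-[(2R)-2,3-dihydroxy-3-methylbutyl]-2,4-dihydroxyphenyl}-3-[4-(methoxymethoxy)phenyl]prop-2-en-1-one F6. Brief treatment with 1 M HCl in MeOH at rt removes the acetal and gives 10.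

**Further compounds**
F1 | step 1 | 1-[2-hydroxy-4-(2-methylbut-3-yn-2-yloxy)phenyl]ethan-1-one | CC(=O)c1ccc(OC(C)(C)C#C)cc1O
F2 | step 1 | 1-[2-hydroxy-4-(2-methylbut-3-en-2-yloxy)phenyl]ethan-1-one | CC(=O)c1ccc(OC(C)(C)C=C)cc1O
F3 | step 3 | 1-[2,4-bis(methoxymethoxy)-3-(3-methylbut-2-en-1-yl)phenyl]ethan-1-one | CC(=O)c1ccc(OCOC)c(CC=C(C)C)c1OCOC
F4 | step 3 | 1-[3-{[(2R)-3,3-dimethyloxiran-2-yl]methyl}-2,4-bis(methoxymethoxy)phenyl]ethan-1-one | CC1(C)O[C@@H]1Cc1c(OCOC)ccc(C(C)=O)c1OCOC
F5 | step 3 | 1-{3-[(2R)-2,3-dihydroxy-3-methylbutyl]-2,4-bis(methoxymethoxy)phenyl}ethan-1-one | CC(C)(O)[C@H](O)Cc1c(OCOC)ccc(C(C)=O)c1OCOC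
F6 | step 4 | (2E)-1-{3-[(2R)-2,3-dihydroxy-3-methylbutyl]-2,4-dihydroxyphenyl}-3-[4-(methoxymethoxy)phenyl]prop-2-en-1-one | CC(C)(O)[C@H](O)Cc1c(O)ccc(C(=O)/C=C/c2ccc(OCOC)cc2)c1O
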